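The dihydropyranone ring is disconnected at O1–C2 and C4–C4a, which leads back to an aryl cinnamate: 2,4-diprenylresorcinol acylated on the future O1 by silyl-protected (E)-2,4-dihydroxycinnamic acid. In one flask, a photo-Fries shift moves the cinnamoyl group from O1 to C4a, and a cinchona amine–thiourea then closes O1 onto C2 of the resulting 2′-hydroxychalcone (6-endo oxa-Michael), setting the (2S) centre. The step exploits the substitution of ring A: C6 and C8 carry prenyl groups, so C4a is the only free carbon ortho or para to O1 and the acyl group has one place to return to. Buffered fluoride then removes the three silyl groups.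

Key step: step 8

Assumption: the pseudoenantiomer (quinidine- or quinine-derived, 9-epi series) of the catalyst 1-[3,5-bis(trifluoromethyl)phenyl]-3-(6′-methoxycinchonan-9-yl)thiourea that gives the (2S) sense is fixed in a first screen, and the route is written for it.

Abbreviations: prenyl = 3-methylbut-2-en-1-yl; TBS = tert-butyldimethylsilyl; MOM = methoxymethyl.

**Route**

Step 1
Reactants: 1 resorcinol
Product: 2 1,3-bis(methoxymethoxy)benzene
Conditions: MOMCl (2.5 equiv), i-Pr2NEt, CH2Cl2, 0 °C to rt
Reagents that add atoms: chloromethyl methyl ether (MOMCl), COCCl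
Why: Double O-alkylation of the phenols with the reactive α-chloro ether (Williamson-type acetal formation) should proceed cleanly and installs two directing groups for the lithiations that follow.

Step 2
Reactants: 2 1,3-bis(methoxymethoxy)benzene; 3 prenyl bromide
Product: 5 1,3-bis(methoxymethoxy)-2-(3-methylbut-2-en-1-yl)benzene, via aryllithium 4 (not isolated)
Conditions: n-BuLi (1.1 equiv), THF, 0 °C to rt; then CuI (10 mol %), 3, −78 °C to rt
Reagents that add atoms: none
Why: Directed ortho-metalation occurs at C2 because this position is flanked by both OMOM groups, and copper-catalysed alkylation of the aryllithium with prenyl bromide favours SN2 over SN2′ attack, so the linear prenyl group should result.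

Step 3
Reactants: 5 1,3-bis(methoxymethoxy)-2-(3-methylbut-2-en-1-yl)benzene; 3 prenyl bromide
Product: 7 1,3-bis(methoxymethoxy)-2,4-bis(3-methylbut-2-en-1-yl)benzene, via aryllithium 6 (not isolated)
Conditions: n-BuLi (1.2 equiv), TMEDA, THF, −20 to 0 °C; then CuI (10 mol %), 3, −78 °C to rt
Reagents that add atoms: none
Why: A second directed ortho-metalation, now at C4 next to one OMOM group (C4 and C6 are equivalent in 5), followed by the same copper-catalysed SN2 alkylation should give the 2,4-diprenyl pattern, ring lithiation being favoured kinetically by coordination of n-BuLi/TMEDA to the acetal oxygen.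

Step 4
Reactants: 7 1,3-bis(methoxymethoxy)-2,4-bis(3-methylbut-2-en-1-yl)benzene
Product: 8 2,4-bis(3-methylbut-2-en-1-yl)benzene-1,3-diol (2,4-diprenylresorcinol)
Conditions: 3 M aq HCl/MeOH (1:10), 40 °C, stopped at full conversion
Reagents that add atoms: none
Why: Acid-catalysed transacetalisation with methanol removes both MOM groups, and mild, short exposure is chosen so that the trisubstituted alkenes are not protonated and do not close chroman rings onto the ortho-hydroxyls.

Step 5
Reactants: 9 (E)-3-(2,4-dihydroxyphenyl)prop-2-enoic acid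
Product: 11 (E)-3-[2,4-bis(TBS-oxy)phenyl]prop-2-enoic acid, via silyl ester 10 (not isolated)
Conditions: TBSCl (3.5 equiv), imidazole, DMF, rt; then AcOH/THF/H2O, rt
Reagents that add atoms: tert-butyldimethylsilyl chloride (TBSCl), CC(C)(C)[Si](C)(C)Cl
Why: Exhaustive silylation followed by selective hydrolysis of the far more labile silyl ester is standard for hydroxycinnamic acids and leaves both phenols protected, which also blocks lactonisation of the 2-OH to a coumarin.

Step 6
Reactants: 8 2,4-diprenylresorcinol; 11 (E)-3-[2,4-bis(TBS-oxy)phenyl]prop-2-enoic acid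
Product: 12 3-hydroxy-2,4-bis(3-methylbut-2-en-1-yl)phenyl (E)-3-[2,4-bis(TBS-oxy)phenyl]prop-2-enoate
Conditions: DCC (1.05 equiv), DMAP (10 mol %), CH2Cl2, 0 °C to rt; 8 in slight excess
Reagents that add atoms: none
Why: Steglich esterification with one equivalent of acid should acylate the 1-OH, flanked by one prenyl group and a hydrogen, in preference to the 3-OH, which is buttressed by two prenyl groups.

Step 7
Reactants: 12 3-hydroxy-2,4-bis(3-methylbut-2-en-1-yl)phenyl (E)-3-[2,4-bis(TBS-oxy)phenyl]prop-2-enoate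
Product: 13 3-(TBS-oxy)-2,4-bis(3-methylbut-2-en-1-yl)phenyl (E)-3-[2,4-bis(TBS-oxy)phenyl]prop-2-enoate
Conditions: TBSOTf (1.3 equiv), 2,6-lutidine, CH2Cl2, 0 °C
Reagents that add atoms: tert-butyldimethylsilyl triflate (TBSOTf), CC(C)(C)[Si](C)(C)OS(=O)(=O)C(F)(F)F
Why: Silylation with the silyl triflate and 2,6-lutidine is effective for hindered 2,6-dialkylphenols and masks the phenol that would end up para to the ketone, where its acidity would deactivate the enone and bind the basic catalyst.

Step 8
Reactants: 13 3-(TBS-oxy)-2,4-bis(3-methylbut-2-en-1-yl)phenyl (E)-3-[2,4-bis(TBS-oxy)phenyl]prop-2-enoate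
Product: 15 (2S)-7-(TBS-oxy)-2-[2,4-bis(TBS-oxy)phenyl]-6,8-bis(3-methylbut-2-en-1-yl)-2,3-dihydro-4H-chromen-4-one, via chalcone 14 (not isolated)
Conditions: hν (λ > 290 nm, medium-pressure Hg lamp, Pyrex), degassed benzene (5 mM), 20 °C; then concentrate, toluene (0.1 M), quinidine- or quinine-derived amine–thiourea (15 mol %, the pseudoenantiomer chosen for (2S)-15), −20 °C
Reagents that add atoms: none
Why: Excitation of the aryl cinnamate cleaves the ArO–C(=O) bond to a caged phenoxyl/cinnamoyl radical pair that recombines at C6 of the ester ring (the future C4a), the only unsubstituted ortho or para carbon because the other ortho carbon and the para carbon carry prenyl groups, and tautomerisation gives 2′-hydroxychalcone 14, which is shielded from further photochemistry by excited-state proton transfer in its chelated o-hydroxyaryl ketone. The closest known reactions are the photo-Fries rearrangement of aryl cinnamates to 2′-hydroxychalcones and the bifunctional amine–thiourea-catalysed cyclisation of 2′-hydroxychalcones to flavanones, run here one after the other in the same flask. The pyranone ring closes by a 6-endo-trig oxa-Michael addition of the O1 phenol to C2. C2 is the only new stereocentre and it is set by the catalyst: the thiourea binds the enone carbonyl while the quinuclidine activates the phenol and delivers it to one face of the E-enone, which has to be the face that gives (2S). The step needs a single acyl destination, which the two prenyl groups secure, and convergence of the E/Z mixture left by photoisomerisation of the cinnamate, which reversible conjugate addition of the amine to the Z-chalcone should provide. Low temperature and the silyl group on O7, which keeps the acidic para-phenol from pairing with the catalyst, are meant to keep the closure under kinetic control.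

Step 9
Reactants: 15 (2S)-7-(TBS-oxy)-2-[2,4-bis(TBS-oxy)phenyl]-6,8-bis(3-methylbut-2-en-1-yl)-2,3-dihydro-4H-chromen-4-one
Product: 16 (2S)-2-(2,4-dihydroxyphenyl)-7-hydroxy-6,8-bis(3-methylbut-2-en-1-yl)-2,3-dihydro-4H-chromen-4-one (CNP0318833.1)
Conditions: TBAF (3.3 equiv), AcOH (3.6 equiv), THF, 0 °C
Reagents that add atoms: none
Why: Fluoride-mediated desilylation of the three aryl silyl ethers is fast at 0 °C, and acetic acid protonates the phenoxides as they form so that retro-oxa-Michael ring opening, and with it loss of the C2 configuration, is avoided while the prenyl groups are untouched.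

**Compound list**

1 | resorcinol (benzene-1,3-diol) | Oc1cccc(O)c1 | starting material
2 | 1,3-bis(methoxymethoxy)benzene | COCOc1cccc(OCOC)c1 | intermediate
3 | prenyl bromide (1-bromo-3-methylbut-2-ene) | CC(C)=CCBr | starting material
4 | [2,6-bis(methoxymethoxy)phenyl]lithium | [Li]c1c(OCOC)cccc1OCOC | intermediate
5 | 1,3-bis(methoxymethoxy)-2-(3-methylbut-2-en-1-yl)benzene | COCOc1cccc(OCOC)c1CC=C(C)C | intermediate
6 | [2,4-bis(methoxymethoxy)-3-(3-methylbut-2-en-1-yl)phenyl]lithium | [Li]c1ccc(OCOC)c(CC=C(C)C)c1OCOC | intermediate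
7 | 1,3-bis(methoxymethoxy)-2,4-bis(3-methylbut-2-en-1-yl)benzene | COCOc1ccc(CC=C(C)C)c(OCOC)c1CC=C(C)C | intermediate
8 | 2,4-bis(3-methylbut-2-en-1-yl)benzene-1,3-diol | Oc1ccc(CC=C(C)C)c(O)c1CC=C(C)C | intermediate
9 | (E)-3-(2,4-dihydroxyphenyl)prop-2-enoic acid (umbellic acid) | OC(=O)/C=C/c1ccc(O)cc1O | starting material
10 | tert-butyldimethylsilyl (E)-3-{2,4-bis[(tert-butyldimethylsilyl)oxy]phenyl}prop-2-enoate | CC(C)(C)[Si](C)(C)OC(=O)/C=C/c1ccc(O[Si](C)(C)C(C)(C)C)cc1O[Si](C)(C)C(C)(C)C | intermediate
11 | (E)-3-{2,4-bis[(tert-butyldimethylsilyl)oxy]phenyl}prop-2-enoic acid | OC(=O)/C=C/c1ccc(O[Si](C)(C)C(C)(C)C)cc1O[Si](C)(C)C(C)(C)C | intermediate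
12 | 3-hydroxy-2,4-bis(3-methylbut-2-en-1-yl)phenyl (E)-3-{2,4-bis[(tert-butyldimethylsilyl)oxy]phenyl}prop-2-enoate | CC(C)=CCc1ccc(OC(=O)/C=C/c2ccc(O[Si](C)(C)C(C)(C)C)cc2O[Si](C)(C)C(C)(C)C)c(CC=C(C)C)c1O | intermediate
13 | 3-[(tert-butyldimethylsilyl)oxy]-2,4-bis(3-methylbut-2-en-1-yl)phenyl (E)-3-{2,4-bis[(tert-butyldimethylsilyl)oxy]phenyl}prop-2-enoate | CC(C)=CCc1ccc(OC(=O)/C=C/c2ccc(O[Si](C)(C)C(C)(C)C)cc2O[Si](C)(C)C(C)(C)C)c(CC=C(C)C)c1O[Si](C)(C)C(C)(C)C | intermediate
14 | (E)-1-{4-[(tert-butyldimethylsilyl)oxy]-2-hydroxy-3,5-bis(3-methylbut-2-en-1-yl)phenyl}-3-{2,4-bis[(tert-butyldimethylsilyl)oxy]phenyl}prop-2-en-1-one | CC(C)=CCc1cc(C(=O)/C=C/c2ccc(O[Si](C)(C)C(C)(C)C)cc2O[Si](C)(C)C(C)(C)C)c(O)c(CC=C(C)C)c1O[Si](C)(C)C(C)(C)C | intermediate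
15 | (2S)-7-[(tert-butyldimethylsilyl)oxy]-2-{2,4-bis[(tert-butyldimethylsilyl)oxy]phenyl}-6,8-bis(3-methylbut-2-en-1-yl)-2,3-dihydro-4H-chromen-4-one | CC(C)=CCc1cc2c(c(CC=C(C)C)c1O[Si](C)(C)C(C)(C)C)O[C@H](c1ccc(O[Si](C)(C)C(C)(C)C)cc1O[Si](C)(C)C(C)(C)C)CC2=O | intermediate
16 | (2S)-2-(2,4-dihydroxyphenyl)-7-hydroxy-6,8-bis(3-methylbut-2-en-1-yl)-2,3-dihydro-4H-chromen-4-one | CC(C)=CCc1cc2c(c(CC=C(C)C)c1O)O[C@H](c1ccc(O)cc1O)CC2=O | target

**Totals**

Total step count: 9.
Longest linear sequence: 8 steps (steps 1, 2, 3, 4, 6, 7, 8, 9, from resorcinol).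

**Steps most likely to fail**

1. Step 8. Two processes threaten it.
   - The light-driven acyl shift may be outrun by E/Z isomerisation, [2+2] dimerisation and escape of the radical pair from the solvent cage.
   - The reversible ring closure on an electron-rich β-aryl enone may drift toward the racemate.

   The fallback sets out from 7 and comes back at 15. It separates bond formation from stereocontrol.
   - A third directed lithiation of 7 (n-BuLi, TMEDA, THF, 0 °C) at the last position ortho to an OMOM group should give the aryllithium F1.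
   - F1 adds to the Weinreb amide F2 (made from 11 with MeNHOMe·HCl, EDC, i-Pr2NEt) and should give, after work-up, the MOM-protected chalcone F3.
   - Dilute HCl in MeOH removes the two MOM groups, which the aryl silyl ethers should survive, and gives the dihydroxychalcone F4.
   - TBSOTf/2,6-lutidine silylates the non-chelated hydroxyl of F4 to give 14.
   - Catalytic DBU in toluene closes 14 to the racemic flavanone F5.
   - Kinetic resolution by Ru–TsDPEN transfer hydrogenation (HCO2H/Et3N) reduces the unwanted (2R)-ketone to the cis-flavan-4-ol F6 and leaves 15. The catalyst antipode that consumes the (2R)-ketone is chosen in a pilot run.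

2. Step 6. Acylation may spread to the hindered hydroxyl and to both hydroxyls. The fallback sets out from 8 and comes back at 14. It replaces regioselective acylation by a regioconvergent rearrangement.
   - The monoester fraction is taken on without separating 12 from its regioisomer, the ester of the hindered hydroxyl F7.
   - Irradiation as in step 8 moves the acyl group of 12 to the ortho carbon and that of F7 to the same carbon, which is para to its oxygen, so both should converge on the dihydroxychalcone F4.
   - TBSOTf/2,6-lutidine then silylates the non-chelated hydroxyl to give 14, which is closed with the thiourea catalyst as in the second stage of step 8.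

3. Step 4. Protonation of the prenyl alkenes and ring closure onto the freed ortho-hydroxyls may compete with acetal cleavage. The fallback sets out from 7 and comes back at 8. It exchanges the acetals for silyl ethers instead of solvolysing them.
   - TMSOTf and 2,2′-bipyridyl in CH2Cl2 at 0 °C, a buffered non-protic medium, should give the bis(trimethylsilyl) ether F8.
   - K2CO3 in MeOH then cleaves the silyl ethers under basic conditions, in which the prenyl groups are inert.

**Further compounds**

F1 | step 8 | [2,4-bis(methoxymethoxy)-3,5-bis(3-methylbut-2-en-1-yl)phenyl]lithium | [Li]c1cc(CC=C(C)C)c(OCOC)c(CC=C(C)C)c1OCOC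
F2 | step 8 | (E)-3-{2,4-bis[(tert-butyldimethylsilyl)oxy]phenyl}-N-methoxy-N-methylprop-2-enamide | CON(C)C(=O)/C=C/c1ccc(O[Si](C)(C)C(C)(C)C)cc1O[Si](C)(C)C(C)(C)C
F3 | step 8 | (E)-1-[2,4-bis(methoxymethoxy)-3,5-bis(3-methylbut-2-en-1-yl)phenyl]-3-{2,4-bis[(tert-butyldimethylsilyl)oxy]phenyl}prop-2-en-1-one | CC(C)=CCc1cc(C(=O)/C=C/c2ccc(O[Si](C)(C)C(C)(C)C)cc2O[Si](C)(C)C(C)(C)C)c(OCOC)c(CC=C(C)C)c1OCOC
F4 | step 8 | (E)-1-[2,4-dihydroxy-3,5-bis(3-methylbut-2-en-1-yl)phenyl]-3-{2,4-bis[(tert-butyldimethylsilyl)oxy]phenyl}prop-2-en-1-one | CC(C)=CCc1cc(C(=O)/C=C/c2ccc(O[Si](C)(C)C(C)(C)C)cc2O[Si](C)(C)C(C)(C)C)c(O)c(CC=C(C)C)c1O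
F5 | step 8 | rac-7-[(tert-butyldimethylsilyl)oxy]-2-{2,4-bis[(tert-butyldimethylsilyl)oxy]phenyl}-6,8-bis(3-methylbut-2-en-1-yl)-2,3-dihydro-4H-chromen-4-one | CC(C)=CCc1cc2c(c(CC=C(C)C)c1O[Si](C)(C)C(C)(C)C)OC(c1ccc(O[Si](C)(C)C(C)(C)C)cc1O[Si](C)(C)C(C)(C)C)CC2=O
F6 | step 8 | (2R,4R)-7-[(tert-butyldimethylsilyl)oxy]-2-{2,4-bis[(tert-butyldimethylsilyl)oxy]phenyl}-6,8-bis(3-methylbut-2-en-1-yl)-3,4-dihydro-2H-chromen-4-ol | O[C@@H]1C[C@H](c2ccc(O[Si](C)(C)C(C)(C)C)cc2O[Si](C)(C)C(C)(C)C)Oc2c(CC=C(C)C)c(O[Si](C)(C)C(C)(C)C)c(CC=C(C)C)cc21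
F7 | step 6 | 3-hydroxy-2,6-bis(3-methylbut-2-en-1-yl)phenyl (E)-3-{2,4-bis[(tert-butyldimethylsilyl)oxy]phenyl}prop-2-enoate | CC(C)=CCc1ccc(O)c(CC=C(C)C)c1OC(=O)/C=C/c1ccc(O[Si](C)(C)C(C)(C)C)cc1O[Si](C)(C)C(C)(C)C
F8 | step 4 | 1,3-bis[(trimethylsilyl)oxy]-2,4-bis(3-methylbut-2-en-1-yl)benzene | C[Si](C)(C)Oc1ccc(CC=C(C)C)c(O[Si](C)(C)C)c1CC=C(C)C
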